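The flavonol is cut at C3 of ring C: this carbon, held between C2 (bonded to O1 and ring B) and the C4 carbonyl, is regarded as a single carbon pushed into the C2–C3 bond of a 2-arylbenzofuran-3-one. In one operation, dibromocarbene adds to the furan enol-ether bond of the silyl enol ether and the adduct opens, creating C2–C3 and C3–C4, enlarging the furan to the 4-pyranone, revealing the C4 carbonyl and leaving bromine at C3 for later exchange to hydroxyl. The precursor is the tert-butyldimethylsilyl enol ether of 4,6-dimethoxy-5,7-dimethyl-2-(2-methoxyphenyl)benzofuran-3-one, whose ring A is fully substituted and built by two directed lithiations.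

Key step: step 6

Remark: the target has no stereocentre; intermediates 9 and 13 are racemic and lose their stereocentres in the flask in which they form.
Remark: compounds that deliver carbon atoms of the target are numbered as reactants; all other reagents appear on the Conditions and reagent lines only.

Step 1
Reactants: 1 2,4,6-trimethoxytoluene; 2 iodomethane
Product: 3 1,3,5-trimethoxy-2,4-dimethylbenzene
Conditions: n-BuLi (1.1 equiv), TMEDA, THF, 0 °C → rt; then MeI, −78 °C → rt
Reagents that add atoms: iodomethane (2), CI
Why: Directed ortho-metalation removes one of the two symmetry-equivalent ring hydrogens, each flanked by two methoxy groups and kinetically far more acidic than the aryl methyl group, and the aryllithium is methylated by SN2 attack on iodomethane.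

Step 2
Reactants: 3 1,3,5-trimethoxy-2,4-dimethylbenzene; 4 methyl chloroformate
Product: 5 methyl 2,4,6-trimethoxy-3,5-dimethylbenzoate
Conditions: n-BuLi (1.2 equiv), TMEDA, THF, 0 °C → rt; then cannulated into ClCO2Me (3 equiv), THF, −78 °C
Reagents that add atoms: methyl chloroformate (4), COC(=O)Cl
Why: A second directed ortho-metalation at the only remaining ring hydrogen gives an aryllithium that is acylated by the chloroformate, while inverse addition and the two ortho methoxy groups should suppress a second addition to the new ester.

Step 3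
Reactants: 5 methyl 2,4,6-trimethoxy-3,5-dimethylbenzoate
Product: 6 methyl 2-hydroxy-4,6-dimethoxy-3,5-dimethylbenzoate
Conditions: BCl3 (1.1 equiv), CH2Cl2, −78 → 0 °C; then H2O
Reagents that add atoms: none
Why: Chelation-directed Lewis acid ether cleavage, in which BCl3 held on the ester carbonyl reaches only an ortho methoxy group; the two ortho groups are equivalent by symmetry, and the six-membered aryloxyboron chelate formed should resist a second cleavage.

Step 4
Reactants: 6 methyl 2-hydroxy-4,6-dimethoxy-3,5-dimethylbenzoate; 7 2-methoxybenzyl chloride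
Product: 8 methyl 4,6-dimethoxy-2-[(2-methoxyphenyl)methoxy]-3,5-dimethylbenzoate
Conditions: K2CO3, NaI (cat.), DMF, 60 °C
Reagents that add atoms: 2-methoxybenzyl chloride (7), COc1ccccc1CCl
Why: Williamson ether synthesis, in which the phenoxide displaces the benzylic chloride (via the iodide formed in situ) by SN2; no other nucleophilic site is present.

Step 5
Reactants: 8 methyl 4,6-dimethoxy-2-[(2-methoxyphenyl)methoxy]-3,5-dimethylbenzoate
Product: 11 tert-butyl{[4,6-dimethoxy-2-(2-methoxyphenyl)-5,7-dimethyl-1-benzofuran-3-yl]oxy}dimethylsilane, via benzofuranone 9 (not isolated), via lithium enolate 10 (not isolated)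
Conditions: LiN(iPr)2 (2.5 equiv), THF, −78 → 0 °C; then TBSCl (3 equiv), DMPU, 0 °C → rt
Reagents that add atoms: tert-butyldimethylsilyl chloride, CC(C)(C)[Si](C)(C)Cl
Why: Anionic cyclisation of Dieckmann type, in which the benzylic α-oxy carbanion attacks the neighbouring ester (5-exo-trig) with loss of methoxide, the acidic C2–H of ketone 9 is removed to give the aromatic 3-oxidobenzofuran 10, and this is silylated on oxygen in the same flask so that the oxidation-prone ketone is never handled.

Step 6
Reactants: 11 tert-butyl{[4,6-dimethoxy-2-(2-methoxyphenyl)-5,7-dimethyl-1-benzofuran-3-yl]oxy}dimethylsilane; 12 bromoform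
Product: 14 3-bromo-5,7-dimethoxy-2-(2-methoxyphenyl)-6,8-dimethyl-4H-chromen-4-one, via dibromocyclopropane 13 (not isolated)
Conditions: CHBr3 (3 equiv), KOtBu (4 equiv), hexane–toluene, −20 °C → rt
Reagents that add atoms: bromoform (12), BrC(Br)Br
Why: α-Elimination of HBr from bromoform by KOtBu gives singlet dibromocarbene, which adds as an electrophile in a concerted [2+1] cycloaddition across the C2=C3 enol-ether bond of 11 to give the cis-fused gem-dibromocyclopropane 13. The bromide lying over the dihydrofuran ring then ionises in concert with disrotatory (two-electron electrocyclic) cleavage of the old furan C2–C3 bond, the lone pairs of O1 and of the siloxy oxygen stabilising the resulting 3-bromo-4-siloxybenzopyrylium ion, and transfer of the silyl group to bromide or tert-butoxide unveils the C4 carbonyl. The closest known reaction type is the dihalocarbene ring expansion of cyclic silyl enol ethers to 2-halo-enones, together with the carbene ring expansion of benzofurans and indoles to 3-halochromenes and 3-haloquinolines (Ciamician–Dennstedt type). Ring C is therefore closed not by a cyclisation but by cheletropic addition followed by electrocyclic five-to-six ring enlargement, the carbene carbon becoming C3 with the new bonds C2–C3 and C3–C4. No stereocentre is created, since the two stereocentres of racemic 13 become sp2 centres on opening. The step needs chemoselectivity for the furan bond over the three benzene rings and a single direction of opening; both follow from the siloxy enol ether, which is the only strongly nucleophilic non-benzenoid π bond (ring A has no free position) and places an oxygen donor at each end of the breaking bond, while the TBS group is bulky enough to survive tert-butoxide in a hydrocarbon solvent until the carbene has added.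

Step 7
Reactants: 14 3-bromo-5,7-dimethoxy-2-(2-methoxyphenyl)-6,8-dimethyl-4H-chromen-4-one
Product: 16 3-hydroxy-5,7-dimethoxy-2-(2-methoxyphenyl)-6,8-dimethyl-4H-chromen-4-one (the target), via pinacol boronate 15 (not isolated)
Conditions: B2pin2, PdCl2(dppf) (cat.), KOAc, 1,4-dioxane, 90 °C; filter through Celite; then 30% H2O2, NaHCO3, THF–H2O, 0 °C → rt
Reagents that add atoms: hydrogen peroxide, OO
Why: Miyaura borylation of the C3 vinyl bromide (oxidative addition to zerovalent palladium eased by the adjacent carbonyl, acetate-assisted transmetalation) followed by hydroperoxide-induced 1,2-migration from boron to oxygen should give the enol, which is the stable hydrogen-bonded 3-hydroxy-4-pyranone; the weak bicarbonate base spares the pyranone ring.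

Compound list
1 | 2,4,6-trimethoxytoluene | COc1cc(OC)c(C)c(OC)c1 | starting material
2 | iodomethane | CI | starting material
3 | 1,3,5-trimethoxy-2,4-dimethylbenzene | COc1cc(OC)c(C)c(OC)c1C | intermediate
4 | methyl chloroformate | COC(=O)Cl | starting material
5 | methyl 2,4,6-trimethoxy-3,5-dimethylbenzoate | COC(=O)c1c(OC)c(C)c(OC)c(C)c1OC | intermediate
6 | methyl 2-hydroxy-4,6-dimethoxy-3,5-dimethylbenzoate | COC(=O)c1c(O)c(C)c(OC)c(C)c1OC | intermediate
7 | 2-methoxybenzyl chloride (1-(chloromethyl)-2-methoxybenzene) | COc1ccccc1CCl | starting material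
8 | methyl 4,6-dimethoxy-2-[(2-methoxyphenyl)methoxy]-3,5-dimethylbenzoate | COC(=O)c1c(OCc2ccccc2OC)c(C)c(OC)c(C)c1OC | intermediate
9 | 4,6-dimethoxy-2-(2-methoxyphenyl)-5,7-dimethyl-1-benzofuran-3(2H)-one (racemic at C2) | COc1ccccc1C1Oc2c(C)c(OC)c(C)c(OC)c2C1=O | intermediate (not isolated)
10 | lithium 4,6-dimethoxy-2-(2-methoxyphenyl)-5,7-dimethyl-1-benzofuran-3-olate | [Li+].COc1ccccc1-c1oc2c(C)c(OC)c(C)c(OC)c2c1[O-] | intermediate (not isolated)
11 | tert-butyl{[4,6-dimethoxy-2-(2-methoxyphenyl)-5,7-dimethyl-1-benzofuran-3-yl]oxy}dimethylsilane | COc1ccccc1-c1oc2c(C)c(OC)c(C)c(OC)c2c1O[Si](C)(C)C(C)(C)C | intermediate (precursor of the key step)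
12 | bromoform | BrC(Br)Br | starting material
13 | tert-butyl{[1,1-dibromo-4,6-dimethoxy-1a-(2-methoxyphenyl)-3,5-dimethyl-1,1a-dihydro-6bH-cyclopropa[b][1]benzofuran-6b-yl]oxy}dimethylsilane (cis-fused, racemic; one enantiomer drawn) | COc1ccccc1[C@]12Oc3c(C)c(OC)c(C)c(OC)c3[C@@]1(O[Si](C)(C)C(C)(C)C)C2(Br)Br | intermediate (not isolated)
14 | 3-bromo-5,7-dimethoxy-2-(2-methoxyphenyl)-6,8-dimethyl-4H-chromen-4-one | COc1ccccc1-c1oc2c(C)c(OC)c(C)c(OC)c2c(=O)c1Br | intermediate (product of the key step)
15 | 5,7-dimethoxy-2-(2-methoxyphenyl)-6,8-dimethyl-3-(4,4,5,5-tetramethyl-1,3,2-dioxaborolan-2-yl)-4H-chromen-4-one | COc1ccccc1-c1oc2c(C)c(OC)c(C)c(OC)c2c(=O)c1B1OC(C)(C)C(C)(C)O1 | intermediate (not isolated)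
16 | 3-hydroxy-5,7-dimethoxy-2-(2-methoxyphenyl)-6,8-dimethyl-4H-chromen-4-one | COc1ccccc1-c1oc2c(C)c(OC)c(C)c(OC)c2c(=O)c1O | target

Total step count: 7
Longest linear sequence: 7 steps (1 → 3 → 5 → 6 → 8 → 11 → 14 → 16)

Steps most likely to fail

Step 6. The silyl enol ether may be desilylated by tert-butoxide before the carbene is captured, the carbene may add only sluggishly to the hindered tetrasubstituted furan bond, or it may be consumed by self-reaction. The fallback sets out from 3 and comes back to the route at 16, building the pyranone by classical condensation chemistry instead of ring expansion.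
- Friedel–Crafts acetylation of 3 (AcCl, AlCl3, CH2Cl2, 0 °C → rt), with loss of the chelated ortho O-methyl group, should give 1-(2-hydroxy-4,6-dimethoxy-3,5-dimethylphenyl)ethan-1-one F1.
- Claisen–Schmidt condensation with 2-methoxybenzaldehyde (KOH, EtOH, rt) should give the chalcone (E)-1-(2-hydroxy-4,6-dimethoxy-3,5-dimethylphenyl)-3-(2-methoxyphenyl)prop-2-en-1-one F2.
- Oxidative cyclisation (cat. I2, DMSO, 130 °C) should give the flavone 5,7-dimethoxy-2-(2-methoxyphenyl)-6,8-dimethyl-4H-chromen-4-one F3.
- Dimethyldioxirane (acetone–CH2Cl2, 0 °C) should give the racemic cis-fused epoxide 4,6-dimethoxy-1a-(2-methoxyphenyl)-3,5-dimethyl-1a,7a-dihydro-7H-oxireno[2,3-b]chromen-7-one F4, which should isomerise with a trace of TsOH to the flavonol 16.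
- Direct Algar–Flynn–Oyamada oxidation of the chalcone is avoided because a 6'-methoxy group is expected to divert that reaction towards aurone formation.

Step 5. The benzylic carbanion may undergo 1,2-Wittig rearrangement, or attack on the doubly ortho-substituted ester may be too slow; O-silylation may also stay incomplete in the presence of methoxide. The fallback sets out from 3 and comes back to the route at 9, closing the furanone by O-alkylation instead of C-acylation.
- Friedel–Crafts acylation of 3 with 2-methoxyphenylacetyl chloride (AlCl3, CH2Cl2, 0 °C → rt), with ortho demethylation, should give the deoxybenzoin 1-(2-hydroxy-4,6-dimethoxy-3,5-dimethylphenyl)-2-(2-methoxyphenyl)ethan-1-one F5.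
- α-Bromination (CuBr2, EtOAc–CHCl3, reflux) should give racemic 2-bromo-1-(2-hydroxy-4,6-dimethoxy-3,5-dimethylphenyl)-2-(2-methoxyphenyl)ethan-1-one F6.
- Intramolecular displacement of bromide by the phenol (NaOAc, EtOH, reflux) should close the ring to 9, which is then silylated separately (TBSOTf, Et3N, CH2Cl2, 0 °C) to 11.

Step 7. Hydrodebromination may outrun the slow transmetalation at the hindered C3 position, or the α-boryl enone may protodeboronate before oxidation. The fallback sets out from 14 and comes back to the route at 16, forming the C3–O bond directly with a protected oxygen nucleophile and no organoboron intermediate.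
- Palladium-catalysed C–O coupling with benzyl alcohol ([Pd(allyl)Cl]2, RockPhos, Cs2CO3, toluene, 90 °C) should give 3-(benzyloxy)-5,7-dimethoxy-2-(2-methoxyphenyl)-6,8-dimethyl-4H-chromen-4-one F7.
- Hydrogenolysis (H2, Pd on carbon, EtOAc, rt) should release 16.

Further compounds
F1 | step 6 | 1-(2-hydroxy-4,6-dimethoxy-3,5-dimethylphenyl)ethan-1-one | CC(=O)c1c(O)c(C)c(OC)c(C)c1OC
F2 | step 6 | (E)-1-(2-hydroxy-4,6-dimethoxy-3,5-dimethylphenyl)-3-(2-methoxyphenyl)prop-2-en-1-one | COc1ccccc1/C=C/C(=O)c1c(O)c(C)c(OC)c(C)c1OC
F3 | step 6 | 5,7-dimethoxy-2-(2-methoxyphenyl)-6,8-dimethyl-4H-chromen-4-one | COc1ccccc1-c1cc(=O)c2c(OC)c(C)c(OC)c(C)c2o1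
F4 | step 6 | 4,6-dimethoxy-1a-(2-methoxyphenyl)-3,5-dimethyl-1a,7a-dihydro-7H-oxireno[2,3-b]chromen-7-one (cis-fused, racemic; one enantiomer drawn) | COc1ccccc1[C@]12O[C@H]1C(=O)c1c(OC)c(C)c(OC)c(C)c1O2
F5 | step 5 | 1-(2-hydroxy-4,6-dimethoxy-3,5-dimethylphenyl)-2-(2-methoxyphenyl)ethan-1-one | COc1ccccc1CC(=O)c1c(O)c(C)c(OC)c(C)c1OC
F6 | step 5 | 2-bromo-1-(2-hydroxy-4,6-dimethoxy-3,5-dimethylphenyl)-2-(2-methoxyphenyl)ethan-1-one (racemic) | COc1ccccc1C(Br)C(=O)c1c(O)c(C)c(OC)c(C)c1OC
F7 | step 7 | 3-(benzyloxy)-5,7-dimethoxy-2-(2-methoxyphenyl)-6,8-dimethyl-4H-chromen-4-one | COc1ccccc1-c1oc2c(C)c(OC)c(C)c(OC)c2c(=O)c1OCc1ccccc1
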